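**Retrosynthetic overview**
- Target ⇐ macrocyclic dialdehyde by a double Dakin oxidation: both phenolic OH groups are carried as CHO groups, so no protecting groups are needed (ring A = methoxy/hydroxy tetrasubstituted ring, ring B = 1,3-phenylene, ring C = hydroxylated trisubstituted ring, ring D = 1,4-phenylene).
- Macrocyclic dialdehyde ⇐ two bibenzyls joined by two aryl C–O bonds in one flask: SNAr for ring D–O–ring C (fluoride ortho to CHO), then copper-catalysed closure of the hindered ring A–O–ring B ether; the 18-membered ring is the only ring formed and it is formed last.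
- Ring A/ring D bibenzyl ⇐ 2-bromoisovanillin + 4-acetoxystyrene (hydroboration, B-alkyl Suzuki).
- Ring B/ring C bibenzyl ⇐ 2-fluoro-4-iodobenzaldehyde + 3-bromostyrene (hydroboration, B-alkyl Suzuki).

Assumption: the SMILES has no stereodescriptor and the molecule has no stereocentre; the 18-membered ring is taken as conformationally mobile, so the target is achiral and no stereocontrol is needed.

**Step 1**
Reactants: 1 2-bromo-3-hydroxy-4-methoxybenzaldehyde; 2 4-acetoxystyrene; 3 9-BBN
Product: 6 3-hydroxy-2-[2-(4-hydroxyphenyl)ethyl]-4-methoxybenzaldehyde, via alkylborane 4 (not isolated), via aryl acetate 5 (not isolated)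
Conditions: 2 (1.3 equiv), 9-BBN (1.25 equiv), THF, 0 °C to rt, 4 h; then 1 (1.0 equiv), Pd(OAc)2 (3 mol%), SPhos (6 mol%), 3 M aq K3PO4, 65 °C; then MeOH, 65 °C, 1 h; 1 M HCl work-up
Reagents that add atoms: none
Why: B-alkyl Suzuki–Miyaura coupling, in which anti-Markovnikov hydroboration gives a primary alkylborane whose hydroxyborate transmetalates to the arylpalladium bromide from 1 (oxidative addition helped by the ortho-formyl group, SPhos coping with the di-ortho-substituted bromide), no B–H is left when the aldehyde is added, and the aqueous phosphate then cleaves the aryl acetate.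

**Step 2**
Reactants: 7 3-bromostyrene; 3 9-BBN; 8 2-fluoro-4-iodobenzaldehyde
Product: 10 4-[2-(3-bromophenyl)ethyl]-2-fluorobenzaldehyde, via alkylborane 9 (not isolated)
Conditions: 7 (1.05 equiv), 9-BBN (1.0 equiv), THF, 0 °C to rt, 4 h; then 8 (1.1 equiv), Pd(dppf)Cl2 (3 mol%), 3 M aq K3PO4, DMF/THF, rt, 12 h
Reagents that add atoms: none
Why: B-alkyl Suzuki–Miyaura coupling, in which zerovalent palladium at room temperature inserts into the C–I bond para to the formyl group far faster than into the unactivated meta C–Br bond, so the bromide survives for the ring closure, and the fluoride is not displaced by aqueous phosphate at this temperature.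

**Step 3**
Reactants: 6 3-hydroxy-2-[2-(4-hydroxyphenyl)ethyl]-4-methoxybenzaldehyde; 10 4-[2-(3-bromophenyl)ethyl]-2-fluorobenzaldehyde
Product: 12 macrocyclic bis(bibenzyl) dialdehyde, via seco bromophenol 11 (not isolated)
Conditions: 6 and 10 (1:1), K3PO4 (4 equiv), DMSO (0.1 M), 110 °C, argon, until 10 is consumed; then dilute with degassed DMSO to 3 mM, CuI (0.5 equiv), picolinic acid (1.0 equiv), 110 °C, 24–36 h
Reagents that add atoms: none
Why: Proposed new method: an orthogonal double O-arylation that stitches two bifunctional bibenzyls head-to-tail into the macrocycle in one flask; without metal only the fluoride ortho to the formyl group can be displaced (addition–elimination through a formyl-stabilised Meisenheimer adduct), and the unhindered, more basic ring D phenoxide should outrun the ring A phenoxide flanked by OMe and the CH2CH2 chain, so 11 forms with one phenoxide and one aryl bromide left at the two chain ends; after dilution the picolinate-ligated monovalent copper phenoxide of ring A adds oxidatively to the ring B C–Br bond and the trivalent copper intermediate closes the 18-membered ring by C–O reductive elimination; the closest known reaction types are SNAr diaryl ether synthesis with 2-fluorobenzaldehydes, the picolinic acid-promoted Ullmann coupling of di-ortho-substituted phenols and intramolecular Ullmann closure of diaryl ether cyclophanes, and the untested elements are their use as a programmed pair for a two-component macrocyclisation and ring closure at a 2,6-disubstituted phenoxide in this ring system.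

**Step 4**
Reactants: 12 macrocyclic bis(bibenzyl) dialdehyde
Product: 14 CNP0179896.0, via bis(formate) 13 (not isolated)
Conditions: mCPBA (2.6 equiv), CH2Cl2, 0 °C to 40 °C; aq Na2S2O3/NaHCO3 wash; then K2CO3 (0.3 equiv), MeOH, rt, under argon; NH4Cl work-up
Reagents that add atoms: mCPBA (3-chloroperoxybenzoic acid), OOC(=O)c1cccc(Cl)c1
Why: Dakin-type Baeyer–Villiger oxidation, in which the electron-rich aryl group of each Criegee adduct (para-OMe on ring A, ortho-aryloxy on ring C) migrates in preference to hydride to give the aryl formate, and mild methanolysis frees the two phenols without touching the methyl ether or the diaryl ethers.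

**Compound list**
1 | 2-bromo-3-hydroxy-4-methoxybenzaldehyde (2-bromoisovanillin) | O=Cc1ccc(OC)c(O)c1Br | starting material
2 | 4-acetoxystyrene (4-vinylphenyl acetate) | CC(=O)Oc1ccc(C=C)cc1 | starting material
3 | 9-borabicyclo[3.3.1]nonane (9-BBN, used as 0.5 M THF solution) | B1C2CCCC1CCC2 | starting material
4 | 4-[2-(9-borabicyclo[3.3.1]nonan-9-yl)ethyl]phenyl acetate | CC(=O)Oc1ccc(CCB2C3CCCC2CCC3)cc1 | intermediate
5 | 4-[2-(2-formyl-6-hydroxy-5-methoxyphenyl)ethyl]phenyl acetate | CC(=O)Oc1ccc(CCc2c(C=O)ccc(OC)c2O)cc1 | intermediate
6 | 3-hydroxy-2-[2-(4-hydroxyphenyl)ethyl]-4-methoxybenzaldehyde (ring A/ring D bibenzyl) | O=Cc1ccc(OC)c(O)c1CCc1ccc(O)cc1 | intermediate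
7 | 3-bromostyrene | C=Cc1cccc(Br)c1 | starting material
8 | 2-fluoro-4-iodobenzaldehyde | O=Cc1ccc(I)cc1F | starting material
9 | 9-[2-(3-bromophenyl)ethyl]-9-borabicyclo[3.3.1]nonane | Brc1cccc(CCB2C3CCCC2CCC3)c1 | intermediate
10 | 4-[2-(3-bromophenyl)ethyl]-2-fluorobenzaldehyde (ring B/ring C bibenzyl) | O=Cc1ccc(CCc2cccc(Br)c2)cc1F | intermediate
11 | 2-[2-[4-[5-[2-(3-bromophenyl)ethyl]-2-formylphenoxy]phenyl]ethyl]-3-hydroxy-4-methoxybenzaldehyde (seco bromophenol) | O=Cc1ccc(OC)c(O)c1CCc1ccc(Oc2cc(CCc3cccc(Br)c3)ccc2C=O)cc1 | intermediate
12 | macrocyclic dialdehyde: the 18-membered target ring system with CHO in place of the OH on ring A and on ring C | COc1ccc(C=O)c2c1Oc1cccc(c1)CCc1ccc(C=O)c(c1)Oc1ccc(cc1)CC2 | intermediate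
13 | bis(formate) of the target (O-formyl on the ring A and ring C oxygens) | COc1ccc(OC=O)c2c1Oc1cccc(c1)CCc1ccc(OC=O)c(c1)Oc1ccc(cc1)CC2 | intermediate
14 | CNP0179896.0: ring A (OMe, O-aryl, CH2, OH on four adjacent carbons) – O – ring B (1,3-phenylene) – CH2CH2 – ring C (4-OH, 3-O-aryl) – O – ring D (1,4-phenylene) – CH2CH2 – back to ring A; achiral | COc1ccc(O)c2c1Oc1cccc(c1)CCc1ccc(O)c(c1)Oc1ccc(cc1)CC2 | target

**Totals**
Total steps: 4. Longest linear sequence: 3 steps (1 → 6 → 12 → 14, or 7 → 10 → 12 → 14).

**Three steps most likely to fail**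

Step 3 (proposed new method). The risks are imperfect discrimination between the two phenoxides in the SNAr stage, oligomerisation, slow copper turnover with the hindered phenoxide at 3 mM, and hydrodebromination. The fallback uses known chemistry and sets out from 6 and 10. The SNAr is run alone (K2CO3, DMF, 110 °C) and the seco bromophenol 11 is isolated and purified. Miyaura borylation (B2pin2, Pd(dppf)Cl2, KOAc, dioxane, 85 °C) gives the pinacol boronate F1. Exchange with excess methylboronic acid (acetone/0.1 M HCl, rt, evaporation) gives the boronic acid F2. A Chan–Lam–Evans oxidative ring closure (Cu(OAc)2 2 equiv, pyridine, 4 Å molecular sieves, CH2Cl2, air, rt, 2 mM) then forms the ring A–O–ring B bond. This runs at room temperature through a divalent copper/arylboron pathway and avoids oxidative addition into an unactivated bromide. It comes back to the route at 12.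

Step 1. The bromide of 1 is flanked by a formyl group and a phenoxide, and the alkylborane could reduce the aldehyde or give β-hydride elimination products. The fallback sets out from 1 and 2. A Heck reaction (Pd(OAc)2, P(o-tol)3, Et3N, DMF, 110 °C) gives the (E)-stilbene acetate F3. Alkene-selective hydrogenation (H2, 10% Pd/C poisoned with Ph2S, EtOAc, rt) keeps the aldehyde and gives 5. Aqueous K2CO3/MeOH then removes the acetate, and the fallback comes back to the route at 6.

Step 2. Any insertion into the C–Br bond of the borane gives oligomers, and the ortho-fluoro aldehyde must survive aqueous base. The fallback sets out from 7 and 8. An iodide-selective ligand-free Heck reaction (Pd(OAc)2, Bu4NCl, NaHCO3, DMF, 70 °C) gives the (E)-stilbene F4. Diimide reduction (dipotassium azodicarboxylate, AcOH, MeOH, rt) saturates the alkene without touching C–Br, C–F or CHO, and the fallback comes back to the route at 10.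

Step 4 is ranked fourth because both aldehyde types have direct Dakin precedent.

**Further compounds**
F1 | step 3 | pinacol boronate of the seco phenol (11 with Bpin in place of Br) | O=Cc1ccc(OC)c(O)c1CCc1ccc(Oc2cc(CCc3cccc(B4OC(C)(C)C(C)(C)O4)c3)ccc2C=O)cc1
F2 | step 3 | boronic acid of the seco phenol (11 with B(OH)2 in place of Br) | O=Cc1ccc(OC)c(O)c1CCc1ccc(Oc2cc(CCc3cccc(B(O)O)c3)ccc2C=O)cc1
F3 | step 1 | 4-[(E)-2-(2-formyl-6-hydroxy-5-methoxyphenyl)ethenyl]phenyl acetate | CC(=O)Oc1ccc(/C=C/c2c(C=O)ccc(OC)c2O)cc1
F4 | step 2 | 4-[(E)-2-(3-bromophenyl)ethenyl]-2-fluorobenzaldehyde | O=Cc1ccc(/C=C/c2cccc(Br)c2)cc1F
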